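**Retrosynthetic overview**

- The strategy rests on rings D and E. In each ring E, C1 (bonded to a ring D oxygen) sits between the oxygenated C2 and C6 and para to the C4 hydroxyl, so a formyl group at C4 can activate fluoride displacement at C1 and then be oxidised to that hydroxyl. Ring D, with three adjacent oxygens and a para oxygen, is 4-O-benzyl methyl gallate with the ester as a latent phenol.
- Right half: both D–O–E bonds by a two-directional SNAr, then Baeyer–Villiger unmasking, ortho-bromination, methylation and a double Suzuki coupling to attach the two phloroglucinyl rings F.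
- Left half: the same SNAr/Baeyer–Villiger pair run twice from 3,5-dimethoxyphenol (ring A), first with a pre-arylated fluoroaldehyde (ring B with its phloroglucinyl ring G), then with the plain fluoroaldehyde (ring C); the resulting phenol becomes a boronic acid.
- Union: debenzylation of ring D and Chan–Lam coupling form the central C–O–D ether; the ester is then taken to the phenol (reduction, oxidation, Baeyer–Villiger) and all 21 methyl ethers are cleaved.
- No ring is constructed; the nine purchased benzene rings are joined in the order D–O–E (twice), E–F (twice), B–G, A–O–B, B–O–C, C–O–D.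

Key step: step 2

Remark: the target has no stereocentre and its three biaryl axes carry symmetric 2,4,6-trioxygenated rings, so nothing stereochemical has to be set; methyl gallate, 4-fluoro-3,5-dimethoxybenzaldehyde, 2,4,6-trimethoxyphenylboronic acid and 3,5-dimethoxyphenol are assumed to be purchasable.

Abbreviations used in names:
- ArE = 2,4,6-trimethoxy-3-(2,4,6-trimethoxyphenyl)phenyl (ring E with ring F).
- ArL = 4-[4-(3,5-dimethoxyphenoxy)-3,5-dimethoxy-2-(2,4,6-trimethoxyphenyl)phenoxy]-3,5-dimethoxyphenyl (rings C, B, G and A).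

**Route**

Step 1
Reactants: 1 methyl gallate
Product: 2 methyl 4-(benzyloxy)-3,5-dihydroxybenzoate
Conditions: BnBr (1.0 equiv), KHCO3, KI (cat.), DMF, rt
Reagents that add atoms: benzyl bromide, BrCc1ccccc1
Why: Williamson ether synthesis in which the weak base ionises only the 4-hydroxyl, the most acidic one because it is para to the ester, so benzylation should occur there.

Step 2
Reactants: 2 methyl 4-(benzyloxy)-3,5-dihydroxybenzoate; 3 4-fluoro-3,5-dimethoxybenzaldehyde (2.4 equiv)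
Product: 4 methyl 4-(benzyloxy)-3,5-bis(4-formyl-2,6-dimethoxyphenoxy)benzoate
Conditions: Cs2CO3 (3 equiv), DMSO, 100 °C, N2
Reagents that add atoms: none
Why: Each cesium phenoxide of 2 adds to the fluorine-bearing C4 of 3 to give a Meisenheimer anion whose charge is carried by the para formyl group, and loss of fluoride restores the arene (addition–elimination SNAr). The closest known reaction type is the displacement of fluoride from 4-fluorobenzaldehydes by phenoxides, used to make diaryl ethers ahead of a Dakin or Baeyer–Villiger unmasking. No ring is closed and no stereocentre is formed; two C–O bonds are made. The step needs complete substitution at both crowded phenoxides and attack only at the fluorinated carbon. This should be secured by the equivalence of the two phenoxides, the small fluoride leaving group, the formyl group as the only acceptor and the excess of 3. The benzyl ether keeps the 4-oxygen out of the reaction, and the ester should survive anhydrous carbonate.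

Step 3
Reactants: 4 methyl 4-(benzyloxy)-3,5-bis(4-formyl-2,6-dimethoxyphenoxy)benzoate
Product: 6 methyl 4-(benzyloxy)-3,5-bis(4-hydroxy-2,6-dimethoxyphenoxy)benzoate, via bis-formate 5 (not isolated)
Conditions: mCPBA (3 equiv), CH2Cl2, 0 °C to rt; then K2CO3 (cat.), MeOH, rt
Reagents that add atoms: mCPBA, OOC(=O)c1cccc(Cl)c1
Why: Baeyer–Villiger oxidation of the aldehydes (Dakin-type) in which the para-oxygenated aryl group migrates to give aryl formates, which methanolysis should cleave without changing the methyl ester or the benzyl ether.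

Step 4
Reactants: 6 methyl 4-(benzyloxy)-3,5-bis(4-hydroxy-2,6-dimethoxyphenoxy)benzoate
Product: 7 methyl 4-(benzyloxy)-3,5-bis(3-bromo-4-hydroxy-2,6-dimethoxyphenoxy)benzoate
Conditions: NBS (2.0 equiv), CH2Cl2, −78 to 0 °C
Reagents that add atoms: N-bromosuccinimide, O=C1CCC(=O)N1Br
Why: Electrophilic aromatic bromination directed by each ring E phenol to one of its two equivalent ortho positions (para is blocked); the first bromine slows a second attack on the same ring and ring D is deactivated by its ester.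

Step 5
Reactants: 7 methyl 4-(benzyloxy)-3,5-bis(3-bromo-4-hydroxy-2,6-dimethoxyphenoxy)benzoate
Product: 8 methyl 4-(benzyloxy)-3,5-bis(3-bromo-2,4,6-trimethoxyphenoxy)benzoate
Conditions: MeI, K2CO3, DMF, rt
Reagents that add atoms: iodomethane, CI
Why: Williamson O-methylation of the two phenols under carbonate, conditions that should leave the ester, the aryl bromides and the benzyl ether untouched.

Step 6
Reactants: 8 methyl 4-(benzyloxy)-3,5-bis(3-bromo-2,4,6-trimethoxyphenoxy)benzoate; 9 2,4,6-trimethoxyphenylboronic acid (5 equiv, added in portions)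
Product: 10 methyl 4-(benzyloxy)-3,5-bis(ArE-oxy)benzoate
Conditions: Pd(OAc)2, SPhos, K3PO4, toluene/H2O (20:1), 100 °C
Reagents that add atoms: none
Why: Suzuki–Miyaura coupling with a bulky electron-rich biarylphosphine on zerovalent palladium, the established way to tetra-ortho-substituted biaryls, with excess boronic acid to offset its protodeboronation.

Step 7
Reactants: 10 methyl 4-(benzyloxy)-3,5-bis(ArE-oxy)benzoate
Product: 11 methyl 4-hydroxy-3,5-bis(ArE-oxy)benzoate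
Conditions: H2 (1 atm), 10% Pd/C, EtOAc/MeOH, rt
Reagents that add atoms: none
Why: Catalytic hydrogenolysis of the benzyl ether, to which aryl methyl ethers, diaryl ethers, biaryl bonds and the ester are inert.

Step 8
Reactants: 3 4-fluoro-3,5-dimethoxybenzaldehyde
Product: 12 2-bromo-4-fluoro-3,5-dimethoxybenzaldehyde
Conditions: NBS (1.05 equiv), MeCN, rt to 50 °C
Reagents that add atoms: N-bromosuccinimide, O=C1CCC(=O)N1Br
Why: Electrophilic aromatic bromination at C2, which is ortho to one methoxy group and para to the other; C2 and C6 are equivalent and the first bromine deactivates the ring toward a second.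

Step 9
Reactants: 12 2-bromo-4-fluoro-3,5-dimethoxybenzaldehyde; 9 2,4,6-trimethoxyphenylboronic acid (2 equiv)
Product: 13 4-fluoro-3,5-dimethoxy-2-(2,4,6-trimethoxyphenyl)benzaldehyde
Conditions: Pd(OAc)2, SPhos, K3PO4, toluene/H2O (10:1), 90 °C
Reagents that add atoms: none
Why: Suzuki–Miyaura coupling in which the ortho formyl group speeds oxidative addition of the hindered bromide, while the fluoride, flanked by two methoxy groups, should not be displaced by the weak phosphate base.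

Step 10
Reactants: 13 4-fluoro-3,5-dimethoxy-2-(2,4,6-trimethoxyphenyl)benzaldehyde; 14 3,5-dimethoxyphenol (1.1 equiv)
Product: 15 4-(3,5-dimethoxyphenoxy)-3,5-dimethoxy-2-(2,4,6-trimethoxyphenyl)benzaldehyde
Conditions: K2CO3, DMF, 90 °C
Reagents that add atoms: none
Why: SNAr of the unhindered ring A phenoxide at the fluorinated carbon para to the formyl group, the same addition–elimination as in step 2, forming the A–O–B ether.

Step 11
Reactants: 15 4-(3,5-dimethoxyphenoxy)-3,5-dimethoxy-2-(2,4,6-trimethoxyphenyl)benzaldehyde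
Product: 17 4-(3,5-dimethoxyphenoxy)-3,5-dimethoxy-2-(2,4,6-trimethoxyphenyl)phenol, via aryl formate 16 (not isolated)
Conditions: mCPBA (1.2 equiv), CH2Cl2, 0 °C; then K2CO3 (cat.), MeOH, rt
Reagents that add atoms: mCPBA, OOC(=O)c1cccc(Cl)c1
Why: Baeyer–Villiger oxidation of the aldehyde with migration of the para-aryloxy-substituted ring and methanolysis of the formate; the short reaction at low temperature should spare the electron-rich methoxyarene rings.

Step 12
Reactants: 17 4-(3,5-dimethoxyphenoxy)-3,5-dimethoxy-2-(2,4,6-trimethoxyphenyl)phenol; 3 4-fluoro-3,5-dimethoxybenzaldehyde (1.3 equiv)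
Product: 18 4-[4-(3,5-dimethoxyphenoxy)-3,5-dimethoxy-2-(2,4,6-trimethoxyphenyl)phenoxy]-3,5-dimethoxybenzaldehyde (ArL–CHO)
Conditions: Cs2CO3, DMSO, 100 °C
Reagents that add atoms: none
Why: SNAr of the ring B phenoxide on the para-formyl-activated fluoride, of the same class as step 2, forming the B–O–C ether with ring C already carrying its two flanking oxygens.

Step 13
Reactants: 18 ArL–CHO
Product: 20 4-[4-(3,5-dimethoxyphenoxy)-3,5-dimethoxy-2-(2,4,6-trimethoxyphenyl)phenoxy]-3,5-dimethoxyphenol (ArL–OH), via aryl formate 19 (not isolated)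
Conditions: mCPBA (1.2 equiv), CH2Cl2, 0 °C; then K2CO3 (cat.), MeOH, rt
Reagents that add atoms: mCPBA, OOC(=O)c1cccc(Cl)c1
Why: Baeyer–Villiger oxidation followed by formate methanolysis, which should place the oxygen on ring C at the carbon that will be bonded to ring D.

Step 14
Reactants: 20 ArL–OH
Product: 21 ArL trifluoromethanesulfonate (ArL–OTf)
Conditions: PhNTf2, Et3N, DMAP (cat.), CH2Cl2, rt
Reagents that add atoms: N-phenylbis(trifluoromethanesulfonimide), O=S(=O)(N(c1ccccc1)S(=O)(=O)C(F)(F)F)C(F)(F)F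
Why: O-sulfonylation of the unhindered phenol with a mild triflyl donor that should not attack the electron-rich rings.

Step 15
Reactants: 21 ArL–OTf
Product: 22 2-(ArL)-4,4,5,5-tetramethyl-1,3,2-dioxaborolane (ArL–Bpin)
Conditions: B2pin2, PdCl2(dppf), KOAc, 1,4-dioxane, 90 °C
Reagents that add atoms: bis(pinacolato)diboron, CC1(C)OB(OC1(C)C)B1OC(C)(C)C(C)(C)O1
Why: Miyaura borylation of an aryl triflate whose carbon has only hydrogen neighbours; acetate is too weak a base to trigger Suzuki homocoupling.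

Step 16
Reactants: 22 ArL–Bpin
Product: 23 ArL boronic acid (ArL–B(OH)2)
Conditions: NaIO4, NH4OAc, acetone/H2O, rt
Reagents that add atoms: water, O
Why: Oxidative deprotection of the pinacol boronate, in which periodate cleaves the pinacol released by hydrolysis and so drives the equilibrium to the free boronic acid.

Step 17
Reactants: 11 methyl 4-hydroxy-3,5-bis(ArE-oxy)benzoate; 23 ArL–B(OH)2 (1.5 equiv)
Product: 24 methyl 4-(ArL-oxy)-3,5-bis(ArE-oxy)benzoate
Conditions: Cu(OAc)2 (2 equiv), pyridine (5 equiv), 4 Å MS, CH2Cl2, dry air, rt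
Reagents that add atoms: none
Why: Chan–Lam coupling, in which the aryl group passes from boron to a divalent copper phenoxide and the C–O bond forms by reductive elimination from trivalent copper at room temperature; the reaction is known for 2,6-disubstituted electron-poor phenols, and the boron-bearing carbon here is unhindered.

Step 18
Reactants: 24 methyl 4-(ArL-oxy)-3,5-bis(ArE-oxy)benzoate
Product: 25 [4-(ArL-oxy)-3,5-bis(ArE-oxy)phenyl]methanol
Conditions: iBu2AlH (3 equiv), CH2Cl2, −78 to 0 °C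
Reagents that add atoms: none
Why: Hydride reduction of the only carbonyl group, the methyl ester, to the benzylic alcohol.

Step 19
Reactants: 25 [4-(ArL-oxy)-3,5-bis(ArE-oxy)phenyl]methanol
Product: 26 4-(ArL-oxy)-3,5-bis(ArE-oxy)benzaldehyde
Conditions: MnO2 (excess), CH2Cl2, rt
Reagents that add atoms: none
Why: Selective heterogeneous oxidation of a benzylic alcohol to the aldehyde, with no over-oxidation and no action on the ethers.

Step 20
Reactants: 26 4-(ArL-oxy)-3,5-bis(ArE-oxy)benzaldehyde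
Product: 28 4-(ArL-oxy)-3,5-bis(ArE-oxy)phenol, via aryl formate 27 (not isolated)
Conditions: mCPBA (1.2 equiv), CH2Cl2, 0 °C; then K2CO3 (cat.), MeOH, rt
Reagents that add atoms: mCPBA, OOC(=O)c1cccc(Cl)c1
Why: Baeyer–Villiger oxidation in which ring D, bearing a para aryloxy group, migrates, followed by formate methanolysis to reveal the ring D hydroxyl.

Step 21
Reactants: 28 4-(ArL-oxy)-3,5-bis(ArE-oxy)phenol
Product: 29 CNP0117322.0 (target)
Conditions: BBr3 (about 3 equiv per methoxy group), CH2Cl2, −78 °C to rt; then MeOH/H2O, under argon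
Reagents that add atoms: none
Why: Lewis-acid demethylation in which bromide attacks the methyl group of each boron-complexed aryl methyl ether (SN2) while diaryl ether and biaryl bonds are not cleaved, and hydrolysis of the aryl borates should free all 22 hydroxyls.

**Compound list**

1 | methyl gallate | COC(=O)c1cc(O)c(O)c(O)c1 | starting material
2 | methyl 4-(benzyloxy)-3,5-dihydroxybenzoate | COC(=O)c1cc(O)c(OCc2ccccc2)c(O)c1 | intermediate
3 | 4-fluoro-3,5-dimethoxybenzaldehyde | COc1cc(C=O)cc(OC)c1F | starting material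
4 | methyl 4-(benzyloxy)-3,5-bis(4-formyl-2,6-dimethoxyphenoxy)benzoate | COC(=O)c1cc(Oc2c(OC)cc(C=O)cc2OC)c(OCc2ccccc2)c(Oc2c(OC)cc(C=O)cc2OC)c1 | intermediate
5 | methyl 4-(benzyloxy)-3,5-bis[4-(formyloxy)-2,6-dimethoxyphenoxy]benzoate (bis-formate) | COC(=O)c1cc(Oc2c(OC)cc(OC=O)cc2OC)c(OCc2ccccc2)c(Oc2c(OC)cc(OC=O)cc2OC)c1 | intermediate
6 | methyl 4-(benzyloxy)-3,5-bis(4-hydroxy-2,6-dimethoxyphenoxy)benzoate | COC(=O)c1cc(Oc2c(OC)cc(O)cc2OC)c(OCc2ccccc2)c(Oc2c(OC)cc(O)cc2OC)c1 | intermediate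
7 | methyl 4-(benzyloxy)-3,5-bis(3-bromo-4-hydroxy-2,6-dimethoxyphenoxy)benzoate | COC(=O)c1cc(Oc2c(OC)cc(O)c(Br)c2OC)c(OCc2ccccc2)c(Oc2c(OC)cc(O)c(Br)c2OC)c1 | intermediate
8 | methyl 4-(benzyloxy)-3,5-bis(3-bromo-2,4,6-trimethoxyphenoxy)benzoate | COC(=O)c1cc(Oc2c(OC)cc(OC)c(Br)c2OC)c(OCc2ccccc2)c(Oc2c(OC)cc(OC)c(Br)c2OC)c1 | intermediate
9 | 2,4,6-trimethoxyphenylboronic acid | COc1cc(OC)c(B(O)O)c(OC)c1 | starting material
10 | methyl 4-(benzyloxy)-3,5-bis[2,4,6-trimethoxy-3-(2,4,6-trimethoxyphenyl)phenoxy]benzoate | COC(=O)c1cc(Oc2c(OC)cc(OC)c(-c3c(OC)cc(OC)cc3OC)c2OC)c(OCc2ccccc2)c(Oc2c(OC)cc(OC)c(-c3c(OC)cc(OC)cc3OC)c2OC)c1 | intermediate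
11 | methyl 4-hydroxy-3,5-bis[2,4,6-trimethoxy-3-(2,4,6-trimethoxyphenyl)phenoxy]benzoate | COC(=O)c1cc(Oc2c(OC)cc(OC)c(-c3c(OC)cc(OC)cc3OC)c2OC)c(O)c(Oc2c(OC)cc(OC)c(-c3c(OC)cc(OC)cc3OC)c2OC)c1 | intermediate
12 | 2-bromo-4-fluoro-3,5-dimethoxybenzaldehyde | COc1cc(C=O)c(Br)c(OC)c1F | intermediate
13 | 4-fluoro-3,5-dimethoxy-2-(2,4,6-trimethoxyphenyl)benzaldehyde | COc1cc(C=O)c(-c2c(OC)cc(OC)cc2OC)c(OC)c1F | intermediate
14 | 3,5-dimethoxyphenol | COc1cc(O)cc(OC)c1 | starting material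
15 | 4-(3,5-dimethoxyphenoxy)-3,5-dimethoxy-2-(2,4,6-trimethoxyphenyl)benzaldehyde | COc1cc(OC)cc(Oc2c(OC)cc(C=O)c(-c3c(OC)cc(OC)cc3OC)c2OC)c1 | intermediate
16 | 4-(3,5-dimethoxyphenoxy)-3,5-dimethoxy-2-(2,4,6-trimethoxyphenyl)phenyl formate | COc1cc(OC)cc(Oc2c(OC)cc(OC=O)c(-c3c(OC)cc(OC)cc3OC)c2OC)c1 | intermediate
17 | 4-(3,5-dimethoxyphenoxy)-3,5-dimethoxy-2-(2,4,6-trimethoxyphenyl)phenol | COc1cc(OC)cc(Oc2c(OC)cc(O)c(-c3c(OC)cc(OC)cc3OC)c2OC)c1 | intermediate
18 | 4-[4-(3,5-dimethoxyphenoxy)-3,5-dimethoxy-2-(2,4,6-trimethoxyphenyl)phenoxy]-3,5-dimethoxybenzaldehyde (ArL–CHO) | COc1cc(OC)cc(Oc2c(OC)cc(Oc3c(OC)cc(C=O)cc3OC)c(-c3c(OC)cc(OC)cc3OC)c2OC)c1 | intermediate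
19 | 4-[4-(3,5-dimethoxyphenoxy)-3,5-dimethoxy-2-(2,4,6-trimethoxyphenyl)phenoxy]-3,5-dimethoxyphenyl formate | COc1cc(OC)cc(Oc2c(OC)cc(Oc3c(OC)cc(OC=O)cc3OC)c(-c3c(OC)cc(OC)cc3OC)c2OC)c1 | intermediate
20 | 4-[4-(3,5-dimethoxyphenoxy)-3,5-dimethoxy-2-(2,4,6-trimethoxyphenyl)phenoxy]-3,5-dimethoxyphenol (ArL–OH) | COc1cc(OC)cc(Oc2c(OC)cc(Oc3c(OC)cc(O)cc3OC)c(-c3c(OC)cc(OC)cc3OC)c2OC)c1 | intermediate
21 | ArL trifluoromethanesulfonate | COc1cc(OC)cc(Oc2c(OC)cc(Oc3c(OC)cc(OS(=O)(=O)C(F)(F)F)cc3OC)c(-c3c(OC)cc(OC)cc3OC)c2OC)c1 | intermediate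
22 | 2-(ArL)-4,4,5,5-tetramethyl-1,3,2-dioxaborolane | COc1cc(OC)cc(Oc2c(OC)cc(Oc3c(OC)cc(B4OC(C)(C)C(C)(C)O4)cc3OC)c(-c3c(OC)cc(OC)cc3OC)c2OC)c1 | intermediate
23 | ArL boronic acid | COc1cc(OC)cc(Oc2c(OC)cc(Oc3c(OC)cc(B(O)O)cc3OC)c(-c3c(OC)cc(OC)cc3OC)c2OC)c1 | intermediate
24 | methyl 4-(ArL-oxy)-3,5-bis(ArE-oxy)benzoate | COC(=O)c1cc(Oc2c(OC)cc(OC)c(-c3c(OC)cc(OC)cc3OC)c2OC)c(Oc2cc(OC)c(Oc3cc(OC)c(Oc4cc(OC)cc(OC)c4)c(OC)c3-c3c(OC)cc(OC)cc3OC)c(OC)c2)c(Oc2c(OC)cc(OC)c(-c3c(OC)cc(OC)cc3OC)c2OC)c1 | intermediate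
25 | [4-(ArL-oxy)-3,5-bis(ArE-oxy)phenyl]methanol | OCc1cc(Oc2c(OC)cc(OC)c(-c3c(OC)cc(OC)cc3OC)c2OC)c(Oc2cc(OC)c(Oc3cc(OC)c(Oc4cc(OC)cc(OC)c4)c(OC)c3-c3c(OC)cc(OC)cc3OC)c(OC)c2)c(Oc2c(OC)cc(OC)c(-c3c(OC)cc(OC)cc3OC)c2OC)c1 | intermediate
26 | 4-(ArL-oxy)-3,5-bis(ArE-oxy)benzaldehyde | O=Cc1cc(Oc2c(OC)cc(OC)c(-c3c(OC)cc(OC)cc3OC)c2OC)c(Oc2cc(OC)c(Oc3cc(OC)c(Oc4cc(OC)cc(OC)c4)c(OC)c3-c3c(OC)cc(OC)cc3OC)c(OC)c2)c(Oc2c(OC)cc(OC)c(-c3c(OC)cc(OC)cc3OC)c2OC)c1 | intermediate
27 | 4-(ArL-oxy)-3,5-bis(ArE-oxy)phenyl formate | O=COc1cc(Oc2c(OC)cc(OC)c(-c3c(OC)cc(OC)cc3OC)c2OC)c(Oc2cc(OC)c(Oc3cc(OC)c(Oc4cc(OC)cc(OC)c4)c(OC)c3-c3c(OC)cc(OC)cc3OC)c(OC)c2)c(Oc2c(OC)cc(OC)c(-c3c(OC)cc(OC)cc3OC)c2OC)c1 | intermediate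
28 | 4-(ArL-oxy)-3,5-bis(ArE-oxy)phenol (the target as its 21-fold methyl ether) | Oc1cc(Oc2c(OC)cc(OC)c(-c3c(OC)cc(OC)cc3OC)c2OC)c(Oc2cc(OC)c(Oc3cc(OC)c(Oc4cc(OC)cc(OC)c4)c(OC)c3-c3c(OC)cc(OC)cc3OC)c(OC)c2)c(Oc2c(OC)cc(OC)c(-c3c(OC)cc(OC)cc3OC)c2OC)c1 | intermediate
29 | CNP0117322.0 | Oc1cc(O)cc(Oc2c(O)cc(Oc3c(O)cc(Oc4c(Oc5c(O)cc(O)c(-c6c(O)cc(O)cc6O)c5O)cc(O)cc4Oc4c(O)cc(O)c(-c5c(O)cc(O)cc5O)c4O)cc3O)c(-c3c(O)cc(O)cc3O)c2O)c1 | target

**Totals and risks**

Total step count: 21 steps.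
Longest linear sequence: 14 steps (steps 8 to 21, from 4-fluoro-3,5-dimethoxybenzaldehyde 3 through the left half to the target).

Three steps most likely to fail:

Step 2 (double SNAr). The second substitution may stall at the mono-ether, because the fluorinated carbon lies between two donor methoxy groups and the remaining phenoxide is crowded; prolonged heating could then erode the aldehyde. The fallback sets out from 2 and the brominated aldehyde 12 of step 8 and comes back to the route at 7. The bromine, meta to the fluoride, adds inductive activation and is the halogen needed later. Double SNAr of 2 with 12 (Cs2CO3, DMSO, 90 °C) would give methyl 4-(benzyloxy)-3,5-bis(3-bromo-4-formyl-2,6-dimethoxyphenoxy)benzoate F1. Baeyer–Villiger oxidation with mCPBA would pass through methyl 4-(benzyloxy)-3,5-bis[3-bromo-4-(formyloxy)-2,6-dimethoxyphenoxy]benzoate F2, and methanolysis would deliver 7 directly, so steps 3 and 4 fall away.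

Step 6 (double Suzuki coupling). Transmetalation and reductive elimination at a biaryl axis with four ortho oxygens may be slower than protodeboronation of the electron-rich boronic acid, leaving mono-coupled or reduced material. The fallback sets out from 2 and the biaryl aldehyde 13 of step 9, where the biaryl bond is made on a small bromide activated by an ortho formyl group, and comes back at 10. Double SNAr of 2 with 13 (Cs2CO3, DMSO, 100 °C) would give methyl 4-(benzyloxy)-3,5-bis[4-formyl-2,6-dimethoxy-3-(2,4,6-trimethoxyphenyl)phenoxy]benzoate F3. Oxidation with mCPBA would form methyl 4-(benzyloxy)-3,5-bis[4-(formyloxy)-2,6-dimethoxy-3-(2,4,6-trimethoxyphenyl)phenoxy]benzoate F4, and methanolysis would give methyl 4-(benzyloxy)-3,5-bis[4-hydroxy-2,6-dimethoxy-3-(2,4,6-trimethoxyphenyl)phenoxy]benzoate F5. Methylation with MeI and K2CO3 would then give 10.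

Step 17 (Chan–Lam union). Aryl transfer to the crowded, electron-poor ring D phenoxide may be slower than protodeboronation, oxidation or homocoupling of the boronic acid. The fallback reverses the roles, so that the unhindered phenoxide of 20 attacks a ring D fluoride activated by a para formyl group, as in step 2; it sets out from 3, 13 and 20 and comes back at 29.
- Demethylation of 3 with BBr3 would give 4-fluoro-3,5-dihydroxybenzaldehyde F6, whose own fluoride is switched off while the two flanking phenoxides are free.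
- Double SNAr of F6, added slowly to excess 13 (Cs2CO3, DMSO, 100 °C), would give 4-fluoro-3,5-bis[4-formyl-2,6-dimethoxy-3-(2,4,6-trimethoxyphenyl)phenoxy]benzaldehyde F7.
- Displacement of its fluoride by the phenoxide of 20 would give the trialdehyde 4-(ArL-oxy)-3,5-bis[4-formyl-2,6-dimethoxy-3-(2,4,6-trimethoxyphenyl)phenoxy]benzaldehyde F8.
- Triple Baeyer–Villiger oxidation with mCPBA would pass through the tris-formate 4-(ArL-oxy)-3,5-bis[4-(formyloxy)-2,6-dimethoxy-3-(2,4,6-trimethoxyphenyl)phenoxy]phenyl formate F9, and methanolysis would give the triphenol 4-(ArL-oxy)-3,5-bis[4-hydroxy-2,6-dimethoxy-3-(2,4,6-trimethoxyphenyl)phenoxy]phenol F10.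
- BBr3 would then cleave its 19 methyl ethers to give 29.

Further compounds
F1 | step 2 | methyl 4-(benzyloxy)-3,5-bis(3-bromo-4-formyl-2,6-dimethoxyphenoxy)benzoate | COC(=O)c1cc(Oc2c(OC)cc(C=O)c(Br)c2OC)c(OCc2ccccc2)c(Oc2c(OC)cc(C=O)c(Br)c2OC)c1
F2 | step 2 | methyl 4-(benzyloxy)-3,5-bis[3-bromo-4-(formyloxy)-2,6-dimethoxyphenoxy]benzoate | COC(=O)c1cc(Oc2c(OC)cc(OC=O)c(Br)c2OC)c(OCc2ccccc2)c(Oc2c(OC)cc(OC=O)c(Br)c2OC)c1
F3 | step 6 | methyl 4-(benzyloxy)-3,5-bis[4-formyl-2,6-dimethoxy-3-(2,4,6-trimethoxyphenyl)phenoxy]benzoate | COC(=O)c1cc(Oc2c(OC)cc(C=O)c(-c3c(OC)cc(OC)cc3OC)c2OC)c(OCc2ccccc2)c(Oc2c(OC)cc(C=O)c(-c3c(OC)cc(OC)cc3OC)c2OC)c1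
F4 | step 6 | methyl 4-(benzyloxy)-3,5-bis[4-(formyloxy)-2,6-dimethoxy-3-(2,4,6-trimethoxyphenyl)phenoxy]benzoate | COC(=O)c1cc(Oc2c(OC)cc(OC=O)c(-c3c(OC)cc(OC)cc3OC)c2OC)c(OCc2ccccc2)c(Oc2c(OC)cc(OC=O)c(-c3c(OC)cc(OC)cc3OC)c2OC)c1
F5 | step 6 | methyl 4-(benzyloxy)-3,5-bis[4-hydroxy-2,6-dimethoxy-3-(2,4,6-trimethoxyphenyl)phenoxy]benzoate | COC(=O)c1cc(Oc2c(OC)cc(O)c(-c3c(OC)cc(OC)cc3OC)c2OC)c(OCc2ccccc2)c(Oc2c(OC)cc(O)c(-c3c(OC)cc(OC)cc3OC)c2OC)c1
F6 | step 17 | 4-fluoro-3,5-dihydroxybenzaldehyde | O=Cc1cc(O)c(F)c(O)c1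
F7 | step 17 | 4-fluoro-3,5-bis[4-formyl-2,6-dimethoxy-3-(2,4,6-trimethoxyphenyl)phenoxy]benzaldehyde | O=Cc1cc(Oc2c(OC)cc(C=O)c(-c3c(OC)cc(OC)cc3OC)c2OC)c(F)c(Oc2c(OC)cc(C=O)c(-c3c(OC)cc(OC)cc3OC)c2OC)c1
F8 | step 17 | 4-(ArL-oxy)-3,5-bis[4-formyl-2,6-dimethoxy-3-(2,4,6-trimethoxyphenyl)phenoxy]benzaldehyde | O=Cc1cc(Oc2c(OC)cc(C=O)c(-c3c(OC)cc(OC)cc3OC)c2OC)c(Oc2cc(OC)c(Oc3cc(OC)c(Oc4cc(OC)cc(OC)c4)c(OC)c3-c3c(OC)cc(OC)cc3OC)c(OC)c2)c(Oc2c(OC)cc(C=O)c(-c3c(OC)cc(OC)cc3OC)c2OC)c1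
F9 | step 17 | 4-(ArL-oxy)-3,5-bis[4-(formyloxy)-2,6-dimethoxy-3-(2,4,6-trimethoxyphenyl)phenoxy]phenyl formate | O=COc1cc(Oc2c(OC)cc(OC=O)c(-c3c(OC)cc(OC)cc3OC)c2OC)c(Oc2cc(OC)c(Oc3cc(OC)c(Oc4cc(OC)cc(OC)c4)c(OC)c3-c3c(OC)cc(OC)cc3OC)c(OC)c2)c(Oc2c(OC)cc(OC=O)c(-c3c(OC)cc(OC)cc3OC)c2OC)c1
F10 | step 17 | 4-(ArL-oxy)-3,5-bis[4-hydroxy-2,6-dimethoxy-3-(2,4,6-trimethoxyphenyl)phenoxy]phenol | Oc1cc(Oc2c(OC)cc(O)c(-c3c(OC)cc(OC)cc3OC)c2OC)c(Oc2cc(OC)c(Oc3cc(OC)c(Oc4cc(OC)cc(OC)c4)c(OC)c3-c3c(OC)cc(OC)cc3OC)c(OC)c2)c(Oc2c(OC)cc(O)c(-c3c(OC)cc(OC)cc3OC)c2OC)c1
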